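Readings and results stem from a simulated flask on assumed constants; noise was put on by code.

- Moles per litre, not per cent of the charge, are the unit I reckon in, so that runs with different charges can be laid side by side.

| setting | birch | ash | maple | flask |
|---|---|---|---|---|
| starting material | 0.80 M | 0.80 M | 1.2 M | 0.80 M |
| partner | 0.44 M | 1.8 M | 0.88 M | 0.880 M |
| free catalyst | 0.40 mM | 0.40 mM | 0.40 mM | 0.40 mM |
| second catalyst | 0.96 mM | 0.96 mM | 0.96 mM | 0.96 mM |
| remark | run made earlier | run made earlier | run made earlier |  |
| time |  |  |  | 2.5 d |

- birch (time / h: target / %, side product / %): 8.00: 23.7, 3.8; 15.0: 39.2, 9.4; 25.0: 47.8, 14.7; 30.0: 50.3, 17.9; 40.0: 52.3, 21.1; 50.0: 53.2, 24.5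
- ash (time / h: target / %, side product / %): 3.00: 16.5, 1.1; 10.0: 62.9, 3.4; 15.0: 79.2, 4.6; 25.0: 92.0, 5.1; 40.0: 94.9, 4.6; 50.0: 94.8, 4.9
- maple (time / h: target / %, side product / %): 10.0: 40.8, 4.5; 20.0: 61.6, 8.2; 30.0: 67.3, 13.4; 40.0: 70.2, 14.8; 50.0: 71.6, 18.0

(each reading ± 0.5 percentage points)

- the numbers in the tables scatter with a standard deviation of 0.5 percentage points
- a reading or a percentage of target counts all its forms, free or not

- share of target in target plus side product at 80 min
- share of target in target plus side product at 2.5 d

- I read from birch that target uses partner one for one: after 50.0 h it stands at 53.2%, and its partner allows 55.0%.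
- I also read from birch that side product per target grows as partner falls, so, with both catalyst charges held as in these runs, I take side made per target made as a constant divided by the partner present. Summed over a run, side product = constant × ln(partner charged / partner left).
- Birch at 15.0 h gives 0.0603 M. I call this the even level, the partner strength at which side product and target grow equally fast, a selectivity factor in concentration form.
- At the early end, ash holds 16.5% target at 3.00 h, and 80 min comes sooner, so I put the flask's partner near its charge. The share is then partner / (partner + even level), or 93.6%.
- At the late end of the flask, starting material is the limiting reagent, with 0.80 M against 0.880 M of partner. I try 0.100 M of side product, and the sum returns 0.0957 M, close enough. The share is 88.0%.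
- My second way is maple, with the same partner charge. At 20.0 h its two products total 0.838 M, near the flask's charge of 0.80 M of starting material, and their share reads 88.3%, which agrees at the late end.
- At the early end, maple's first reading gives 90.1%, but that is an average while partner fell to 0.390 M, so I keep 93.6%.
- The forecast says 86% at 80 min and 89.7% at 2.5 d, with the reading that “Target shows a lag of roughly 0.5–0.8 h”, and its early share stands below mine.
- The flask gives 93.5% at 80 min and 88.8% at 2.5 d.

    partner + catalyst intermediate → second catalyst + target (k = 10.7 M⁻¹ min⁻¹)
    second catalyst + open intermediate ⇌ catalyst intermediate (K = 0.550 M⁻¹, k = 16.6 M⁻¹ min⁻¹)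
    crystals ⇌ target, rate k3*(cs3 - [target]) while solid is left; crystals form when [target] > cs3 (solubility = 13.0 mM, k = 0.213 min⁻¹)
    open intermediate → side product (k = 2.49 × 10⁻⁴ min⁻¹)
    starting material + free catalyst → free catalyst + open intermediate (k = 6.95 M⁻¹ min⁻¹)

- At 2.5 d the flask holds 0% of its starting material and 20% of its partner, each as a part of its charge. With its 87.9% target, the even level gives 12.1% side product, and the flask holds 11.0%. A neighbouring flask has 2.0 M of starting material and the same partner, so the even level again gives 93.6% at 80 min, and that neighbour shows 93.1%.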